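The runs are simulated from invented constants; the scatter is artificial.

A flat curve of left-handed product tempts you to book the rest of the charge as substrate lying unused, so keep the ledger before you read the plateau.

| setting | dusk | autumn | flask |
|---|---|---|---|
| left-handed substrate | 35 mM | 35 mM | 35 mM |
| right-handed substrate | 35 mM | 35 mM | 35 mM |
| partner | 77 mM | 77 mM | 77.0 mM |
| racemization catalyst | 70 µM | 70 µM | 70 µM |
| precatalyst | 1.8 mM | 1.8 mM | 1.8 mM |
| temperature | 25 °C | 20 °C | 25 °C |
| remark | the very flask that is asked about, followed so far | run made earlier |  |
| time |  |  | 8.0 d |

| run | time / h | left-handed product / % | left-handed substrate / % |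
|---|---|---|---|
| dusk | 10.0 | 57.3 | 9.9 |
| dusk | 30.0 | 68.6 | 2.3 |
| dusk | 48.0 | 70.3 | 0.7 |
| dusk | 72.0 | 71.9 | 0.3 |
| dusk | 120 | 71.8 | 0.1 |
| autumn | 10.0 | 45.8 | 16.1 |
| autumn | 30.0 | 64.4 | 3.6 |
| autumn | 48.0 | 67.8 | 0.8 |
| autumn | 72.0 | 70.5 | 0.8 |
| autumn | 120 | 70.1 | 0 |

(scatter of a reading: 0.5 percentage points)

- red: at 8.0 d take out 90% of the left-handed product then present, then wait 2.5 d
- grey: at 8.0 d add partner, 100% of the amount charged, then wait 2.5 d
- ochre: change nothing and wait 2.5 d more
- violet: at 8.0 d raise the temperature by 20 K, then wait 2.5 d
- blue: at 8.0 d add racemization catalyst, 100% of the amount charged, then wait 2.5 d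

- free catalyst is single-handed; left-handed substrate and right-handed substrate are mirror images of each other, charged as a racemate, each of them at the stated concentration
- left-handed product taken out counts as made
- "the catalyst" is free catalyst with its forms; racemization catalyst is a second catalyst
- additions bring no volume worth counting

- left-handed product, in percent of the left-handed substrate and right-handed substrate together first charged, at 8.0 d
- the option that brings most further left-handed product ("none" if no option brings more than 2 percentage points) (red / grey / ochre / violet / blue / none)
- left-handed product present, with what was taken out counted in, in percent of the left-handed substrate and right-handed substrate together first charged, after red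
- left-handed product present, with what was taken out counted in, in percent of the left-handed substrate and right-handed substrate together first charged, after ochre

1. The dusk run is the asked flask, followed so far. Its substrates together come to 70.0 mM, which is less than the 77.0 mM of partner. I therefore take the substrate pool as the limiting reagent, with one partner per substrate.

2. The ledger has four entries: left-handed product, right-handed product, left-handed substrate and right-handed substrate. The dusk run shows two of them. The racemization catalyst swaps the two substrates, so I take c(right-handed substrate) equal to c(left-handed substrate). The substrate still open is then twice the left-handed reading, a correction to the charge.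

3. At 120 h the readings of the dusk run give 71.9%. This is the left share: left-handed product divided by the substrate converted so far.

4. At 10.0 h the same reckoning gives 71.4%, although 19.8% of the charge was still open then. The two differ by 0.5 percentage points, against a scatter of 0.5 points per reading. So I book the gap, 28.1%, as right-handed product and not as right-handed substrate.

5. At the last reading of the dusk run the open entry is 0.2 points, less than the 2 points an option must bring. My reckoning is therefore about 71.9% at 8.0 d, the same after red and ochre, and none as best.

6. The forecast gives 72%, 72.1% after red, 72.1% after ochre, and blue as best: “Fresh racemization catalyst should convert much of the stranded right-handed substrate”. On best, my reckoning differs from it.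

The asked flask gives 71.4% at 8.0 d, 71.4% after red and 71.4% after ochre, and the answer to best is none, with blue bringing 0 points.

    partner + free catalyst + left-handed substrate → free catalyst + left-handed product (k = 4400 M⁻² min⁻¹, Ea = 43.0 kJ mol⁻¹)
    partner + free catalyst + right-handed substrate → free catalyst + right-handed product (k = 1700 M⁻² min⁻¹, Ea = 38.0 kJ mol⁻¹)
    left-handed substrate + racemization catalyst ⇌ right-handed substrate + racemization catalyst, rate k3*[racemization catalyst]*[left-handed substrate] forward; the back reaction follows from the equilibrium constant (k = 450 M⁻¹ min⁻¹, Ea = 43.0 kJ mol⁻¹)
    2 free catalyst ⇌ resting dimer, settled at all times (K = 37000 M⁻¹, ΔH = −62.0 kJ mol⁻¹)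
    partner + precatalyst → free catalyst + spent reagent (k = 0.00270 M⁻¹ min⁻¹, Ea = 79.0 kJ mol⁻¹)
    (constants at 25 °C)

At 192 h the asked flask holds 0% right-handed substrate and 28.6% right-handed product. Now take the neighbour charged with 46 mM of partner, which has 0% partner left at 192 h. The left share times that partner, divided by the pool, gives 47.2% left-handed product, and that neighbour holds 47.1%.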